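**Numbering.** Ring A is counted from the quaternary carbon: C1 (quaternary), C2 (carbonyl), C3 (side-chain carbon), C4 (central oxygen), C5 (acyl carbon), C6 (ring B oxygen). Ring B atoms are O1′ (on C6), C2′, C3′ and C4′ (carbonyl on C5). Compounds are numbered 1–25 in order of appearance in the steps.

## Analysis of the target

Target 25 is a dearomatised acylphloroglucinol. Ring A is oxygenated at C2, C4 and C6 and fused through C5–C6 to a 2,3-dimethyl-2,3-dihydropyran-4-one ring B. C1 carries a prenyl group and a [(1S,3R)-2,2-dimethyl-3-isopropenylcyclobutyl]methyl group, C3 carries an (S)-CH(propyl)CH2CO2H chain, and the C2/C4 oxygens form an enolised β-diketone.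

The six stereocentres fall into four groups that no ring or short chain ties together: the cis pair on the cyclobutane, C1 (R), the side-chain carbon (S), and the cis pair C2′ (R)/C3′ (S). None can be set by relay from another.

Sensitive groups are:
- the isopropenylcyclobutane, where a cation next to the four-membered ring leads to ring expansion;
- the prenyl group beside enol oxygens, which acid closes to a chroman;
- C3′, α to the ring B ketone, where the cis isomer can epimerise or ring B can open by retro-oxa-Michael reaction;
- the carboxylic acid, which sits 1,5 to both O4 and O2.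

The hard point is C1. Its two carbon arms are both CH2R groups and its two ring neighbours are both carbonyl-level carbons. It is a stereocentre only because one half of ring A carries the C3 chain and the other the C5 acyl group. The question of which oxygen closes ring B is tied to the same distinction.

The strategy rests on this feature: while C3 and C5 are both CH2, the 2,2-dialkylcyclohexane-1,3,5-trione has a local mirror plane through C1 and C4, and C1 is not stereogenic. The first substitution at C3 or C5 creates the stereocentre. If the same event ties O4 into a δ-lactone with the acid chain, O6 is the only oxygen left for ring B.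

## Retrosynthetic reasoning

**25 to 24.** The O4–acyl bond of the δ-lactone is the last bond cleaved in the forward direction. Keeping the acid and O4 joined through the whole endgame masks both at once and leaves O6 as the only enol oxygen next to C5. The forward step has to open an activated enol ester without disturbing C3′.

**24 to 23.** Ring B is cut at O6–C2′. This bond can be made by SN2 displacement with inversion at a carbinol of known configuration, so both ring B centres come from a small building block. Building ring B from a C5 propionyl group and a two-carbon aldehyde was set aside: it would create C2′ and C3′ on the full skeleton, where the nearest stereocentre is five bonds away and nothing fixes their sense. The gain of the chosen cut is secure cis geometry and absolute configuration. The forward step has to be substitution and not elimination.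

**23 to 22 to 15 and 20.** The C5–C4′ bond is cut by C-acylation of the one ring carbon of lactone 15 that still bears hydrogen, using acid chloride 20. The acylation must not use a nucleophilic acyl-transfer catalyst, which could move the lactone from O4 to O2 and lose the regiochemical block. The enol is therefore capped as silyl dienol ether 21 and acylated under Lewis acid. Acid chloride 20 goes back through 19 and 18 to the anti hydroxy ester 17, and this to ethyl (S)-3-hydroxybutanoate 16, so C2′ comes from the chiral pool and C3′ from one diastereoselective methylation.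

**15 to 13 and 14.** This is the central cut: the C3–CH(propyl) bond and the O4–acyl bond of the dihydropyranone. Both lead back to the C1-symmetric trione 13 and (E)-hex-2-enal 14. Cutting here means C1 need not be made as a stereocentre by alkylation. One catalytic annulation has to choose one of the two ring CH2 groups, set the side-chain centre and put the lactone on O4.

**13 to 12 to 11.** Ring A is opened at C5–C6 (Claisen closure of the diketo ester 12) and then at C3–C4 (C-acetylation of the methyl ketone of 11). An acetoacetate already contains C1, C2, C3 and C6, so one acetylation and one ring closure finish the ring without a decarboxylation. The quaternary carbon of 11 and 12 is a stereocentre of no consequence, because it vanishes when the two arms become equal in 13.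

**11 to 9 to 7, 8 and 10.** Two enolate alkylations of methyl acetoacetate 8 are used, first with the hindered iodide 7 on the unsubstituted enolate and then with the reactive prenyl bromide 10.

**7 to 1.** The cyclobutane is taken from (1R,5R)-α-pinene 1. Allylic oxidation to verbenone 2 and cleavage of the enone give the C9 keto acid 3, in which the cis-1,3 relationship is inherited from the bicycle. The acetyl group becomes the isopropenyl group (4 to 5) and the carboxyl group becomes CH2I (5 to 6 to 7).

## Alternatives that were turned down

**Alternative 1:** The cyclobutane is not taken from a terpene but made by cutting the CMe2–CH bond and the bond from the carbonyl-derived carbon to the ring CH2. In the forward step the keteniminium salt from the C2-symmetric amide A2 adds to the alkene of allyl benzoate A3, and hydrolysis gives cyclobutanone A1.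
- For: it does not depend on the optical purity or available enantiomer of a natural product, and keteniminium [2+2] additions to unactivated alkenes are an established reaction type. On freedom of absolute configuration it is stronger than the chosen route.
- Against: A1 has one of the two ring stereocentres and a carbonyl where the target has a CH bearing isopropenyl. Three carbons must be added and the cis relation to the CH2O arm must be created on a nearly flat ring with a gem-dimethyl group on one flank. That is an estimated four to five steps to reach alcohol 6, with a diastereoselection that must be won.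
- Comparison: from 1 alcohol 6 is reached in five steps, the acetyl group already is the isopropenyl skeleton, and the cis relation cannot fail. Alternative 1 also leaves the real problem, C1, untouched.

**Alternative 2:** The CMe2–CH bond of the cyclobutane is cut last, so the cyclobutylmethyl arm becomes an open lavandulyl chain in precursor A5. In the forward step a cobalt hydride transfers a hydrogen atom to the isopropenyl CH2 of A5, the tertiary radical is oxidised to the cation, the CH of the trisubstituted alkene three atoms away attacks it, and proton loss gives lactone A4, which has the structure of 24.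
- For: it follows the likely biogenesis and replaces the six-step terpene degradation (steps 1–6) by an acyclic C10 unit. If it worked it would be stronger in step count.
- Against: four-membered ring closure by cation–alkene addition must beat faster exits of the same cation. These are capture by O2 or O6 of ring A through a six-membered transition state, and proton loss back to an alkene. Hydrogen-atom transfer to the two other trisubstituted alkenes of A5 also competes. Nothing in A5 controls the new ring centre, and the attempt is made on the most advanced intermediate.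
- Comparison: the chosen route pays six steps for a cyclobutane of secured constitution and cis configuration. Its one unprecedented step sits at trione 13, which is cheap to remake.

**Alternative 3:** Ring A is cut at C2–C3 and C5–C6, with C1 already stereodefined in the malonic half-ester chloride A7 and the C5 propionyl group already present in the bis-silyl dienol ether A8. In the forward step the terminal carbon of A8 is acylated by A7, and base then drives the central carbon onto the methyl ester to give the propionyl trione A6.
- For: both bond formations are known reaction types. The C5 acyl group arrives with the ring; on this point alternative 3 is stronger, because the weakest conventional step of the chosen route is the C-acylation of lactone 15 (step 16).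
- Against: the stereochemical problem is only moved to A7. Its quaternary carbon bears two ester-level carbons and two CH2R groups, which no reliable alkylation or desymmetrisation tells apart, so a resolution would be needed. A6 still lacks the C3 chain and its stereocentre. In A6 both O4 and O6 flank the acyl group, so ring B has no reason to close on O6.
- Comparison: the chosen route creates C1 and the side-chain centre in one catalytic step from a precursor that needs two plain alkylations, and the same step blocks O4. It pays with a harder acylation afterwards.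

Key step: step 11

Remark: 25 and the enolisable intermediates (13, 15, 22, 23) are drawn as one tautomer each; tautomeric mixtures are expected.

Remark: the enantiomer of the aminoindanol-derived triazolium salt that gives the S configuration at the CH(propyl) carbon is chosen by trial.

## Route

Step 1
Reactants: 1 (1R,5R)-α-pinene
Product: 2 (1R,5R)-verbenone
Conditions: t-BuOOH (70% aq.), CrO3 (5 mol %), CH2Cl2, rt
Reagents that add atoms: tert-butyl hydroperoxide, CC(C)(C)OO
Why: Allylic C–H oxidation of the ring CH2 beside the trisubstituted alkene gives the enone; both stereocentres are bridgeheads and cannot epimerise.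

Step 2
Reactants: 2 (1R,5R)-verbenone
Product: 3 (1R,3S)-3-acetyl-2,2-dimethylcyclobutane-1-carboxylic acid (cis-pinononic acid)
Conditions: RuCl3·xH2O (2 mol %), NaIO4 (4.1 equiv), EtOAc/MeCN/H2O, rt
Reagents that add atoms: sodium periodate (NaIO4), [Na+].[O-]I(=O)(=O)=O
Why: RuO4 formed in situ cleaves the enone C=C and the α-keto acid on the carbonyl side loses CO2 oxidatively; the cis-1,3 relationship is inherited from the bicycle.

Step 3
Reactants: 3 (1R,3S)-3-acetyl-2,2-dimethylcyclobutane-1-carboxylic acid
Product: 4 methyl (1R,3S)-3-acetyl-2,2-dimethylcyclobutane-1-carboxylate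
Conditions: MeI, KHCO3, DMF, rt
Reagents that add atoms: iodomethane, CI
Why: SN2 O-methylation of the carboxylate; hydrogen carbonate is too weak a base to epimerise the acetyl-bearing ring carbon.

Step 4
Reactants: 4 methyl (1R,3S)-3-acetyl-2,2-dimethylcyclobutane-1-carboxylate
Product: 5 methyl (1R,3R)-2,2-dimethyl-3-(prop-1-en-2-yl)cyclobutane-1-carboxylate
Conditions: Zn, CH2Br2, TiCl4, THF/CH2Cl2, 0 °C to rt
Reagents that add atoms: dibromomethane, BrCBr
Why: Lombardo–Takai methylenation; the non-basic gem-dimetal reagent converts the ketone into the isopropenyl group without enolising the neighbouring ring CH and does not touch the ester.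

Step 5
Reactants: 5 methyl (1R,3R)-2,2-dimethyl-3-(prop-1-en-2-yl)cyclobutane-1-carboxylate
Product: 6 [(1R,3R)-2,2-dimethyl-3-(prop-1-en-2-yl)cyclobutyl]methanol
Conditions: LiAlH4, Et2O, 0 °C
Reagents that add atoms: none
Why: Hydride reduction of the ester to the primary alcohol; no stereocentre is involved.

Step 6
Reactants: 6 [(1R,3R)-2,2-dimethyl-3-(prop-1-en-2-yl)cyclobutyl]methanol
Product: 7 (1R,3R)-1-(iodomethyl)-2,2-dimethyl-3-(prop-1-en-2-yl)cyclobutane
Conditions: I2, PPh3, imidazole, CH2Cl2, 0 °C to rt
Reagents that add atoms: iodine, II
Why: Appel-type iodination through the alkoxyphosphonium salt, an SN2 reaction at the primary carbon.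

Step 7
Reactants: 7 (1R,3R)-1-(iodomethyl)-2,2-dimethyl-3-(prop-1-en-2-yl)cyclobutane; 8 methyl acetoacetate
Product: 9 methyl 2-{[(1S,3R)-2,2-dimethyl-3-(prop-1-en-2-yl)cyclobutyl]methyl}-3-oxobutanoate
Conditions: 8 (3 equiv), NaH (2.8 equiv), THF/DMF, 0 °C; then 7, 60 °C
Reagents that add atoms: none
Why: SN2 C-alkylation of the acetoacetate enolate by the primary iodide; the excess of enolate suppresses dialkylation, and the new carbon is configurationally labile and of no consequence.

Step 8
Reactants: 9 methyl 2-{[(1S,3R)-2,2-dimethyl-3-(prop-1-en-2-yl)cyclobutyl]methyl}-3-oxobutanoate; 10 prenyl bromide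
Product: 11 methyl 2-acetyl-2-{[(1S,3R)-2,2-dimethyl-3-(prop-1-en-2-yl)cyclobutyl]methyl}-5-methylhex-4-enoate (both epimers at C2)
Conditions: NaH, THF, 0 °C to rt
Reagents that add atoms: none
Why: Second enolate C-alkylation with the reactive allylic bromide builds the quaternary carbon; its two epimers converge in step 10.

Step 9
Reactants: 11 methyl 2-acetyl-2-{[(1S,3R)-2,2-dimethyl-3-(prop-1-en-2-yl)cyclobutyl]methyl}-5-methylhex-4-enoate
Product: 12 methyl 2-{[(1S,3R)-2,2-dimethyl-3-(prop-1-en-2-yl)cyclobutyl]methyl}-2-(3-methylbut-2-en-1-yl)-3,5-dioxohexanoate (both epimers at C2)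
Conditions: 1-acetylbenzotriazole, MgBr2·OEt2, i-Pr2NEt, CH2Cl2, rt
Reagents that add atoms: 1-acetyl-1H-benzotriazole, CC(=O)n1nnc2ccccc21
Why: Crossed Claisen acylation by soft enolisation; the magnesium-chelated methyl ketone is the only enolisable site and is C-acetylated, and no alkoxide is present that could cleave the non-enolisable β-keto ester by retro-Claisen reaction.

Step 10
Reactants: 12 methyl 2-{[(1S,3R)-2,2-dimethyl-3-(prop-1-en-2-yl)cyclobutyl]methyl}-2-(3-methylbut-2-en-1-yl)-3,5-dioxohexanoate
Product: 13 2-{[(1S,3R)-2,2-dimethyl-3-(prop-1-en-2-yl)cyclobutyl]methyl}-2-(3-methylbut-2-en-1-yl)cyclohexane-1,3,5-trione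
Conditions: LiN(i-Pr)2 (3.3 equiv), THF, −78 to 0 °C; then cold 1 M HCl
Reagents that add atoms: none
Why: Dieckmann-type Claisen condensation; the terminal carbon of the 1,3-diketone dianion attacks the ester (6-exo-trig) and the stable trione enolate drives the closure; in 13 the two ring arms are identical, so the former stereocentre disappears.

Step 11
Reactants: 13 2-{[(1S,3R)-2,2-dimethyl-3-(prop-1-en-2-yl)cyclobutyl]methyl}-2-(3-methylbut-2-en-1-yl)cyclohexane-1,3,5-trione; 14 (E)-hex-2-enal
Product: 15 (4S,6R)-6-{[(1S,3R)-2,2-dimethyl-3-(prop-1-en-2-yl)cyclobutyl]methyl}-6-(3-methylbut-2-en-1-yl)-4-propyl-3,4-dihydro-2H-chromene-2,5,7(6H,8H)-trione (enol lactone on O4)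
Conditions: cis-2-mesityl-5a,10b-dihydro-4H,6H-indeno[2,1-b][1,2,4]triazolo[4,3-d][1,4]oxazin-2-ium chloride (10 mol %, whichever enantiomer gives (4S)-15), 3,3′,5,5′-tetra-tert-butyldiphenoquinone (1.05 equiv), 14 (1.05 equiv), i-Pr2NEt (1.2 equiv), 4 Å MS, toluene, 0 °C to rt
Reagents that add atoms: none
Why: Proposed new method: the carbene adds to 14, the enaminol is oxidised by the diphenoquinone to the α,β-unsaturated acyl azolium, the enol of 13 adds through one ring CH to its β-carbon (directly or by O-addition and [3,3] shift), and after proton transfer O4 attacks the acyl azolium and releases the carbene; the closest known reaction type is the carbene-catalysed oxidative annulation of enals with cyclic 1,3-diketones to 3,4-dihydropyran-2-ones, which has not been applied to a 2,2-dialkyl-1,3,5-trione whose two CH2 groups must be told apart. The dihydropyranone ring closes by 6-exo-trig acyl transfer from the azolium to the enol oxygen. The CH(propyl) centre (S) is set by the catalyst, whose fused aminoindanol wall leaves one face of the acyl azolium open. C1 becomes a stereocentre (R) through the choice between the diastereotopic C3 and C5: the catalyst pairs its open β-face with one face of the enol, and with that pairing one ring CH is reached past the slim prenyl arm and the other past the β-branched cyclobutylmethyl arm, so the route needs the first of these to be the carbon that gives R. O4 and not O2 should be acylated because, once C3 is alkylated, the enolate sits in the still unsubstituted C4–C5–C6 unit, where O4 carries charge and can reach the acyl carbon, while O2 is a ketone oxygen beside the quaternary carbon. A second annulation at C5 is held back by using 14 and the oxidant in only slight excess. The step therefore needs catalyst control of the β-face, a substrate-aided choice of the ring CH and kinetic lactonisation on O4; a weak base and a short reaction time are chosen so that the carbene does not reopen the lactone.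

Step 12
Reactants: 16 ethyl (S)-3-hydroxybutanoate
Product: 17 ethyl (2S,3S)-3-hydroxy-2-methylbutanoate
Conditions: LiN(i-Pr)2 (2.2 equiv), THF, −50 to −20 °C; MeI, DMPU, −78 to 0 °C
Reagents that add atoms: iodomethane, CI
Why: Fráter–Seebach alkylation; the chelated alkoxide enolate is methylated on the face away from the C3 methyl group, which gives the anti isomer and sets the future C3′.

Step 13
Reactants: 17 ethyl (2S,3S)-3-hydroxy-2-methylbutanoate
Product: 18 ethyl (2S,3S)-3-(tert-butyldimethylsilyloxy)-2-methylbutanoate
Conditions: TBSCl, imidazole, DMF, rt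
Reagents that add atoms: tert-butyldimethylsilyl chloride, CC(C)(C)[Si](C)(C)Cl
Why: Silylation protects the carbinol through acid chloride formation and acylation.

Step 14
Reactants: 18 ethyl (2S,3S)-3-(tert-butyldimethylsilyloxy)-2-methylbutanoate
Product: 19 (2S,3S)-3-(tert-butyldimethylsilyloxy)-2-methylbutanoic acid
Conditions: LiOH, THF/MeOH/H2O, 0 °C to rt; 1 M HCl to pH 3
Reagents that add atoms: lithium hydroxide (LiOH), [Li+].[OH-]
Why: Ester saponification; the α-centre of a simple ester is not enolised by cold hydroxide and the silyl ether is stable.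

Step 15
Reactants: 19 (2S,3S)-3-(tert-butyldimethylsilyloxy)-2-methylbutanoic acid
Product: 20 (2S,3S)-3-(tert-butyldimethylsilyloxy)-2-methylbutanoyl chloride
Conditions: 1-chloro-N,N,2-trimethylprop-1-en-1-amine, CH2Cl2, 0 °C to rt; used crude
Reagents that add atoms: 1-chloro-N,N,2-trimethylprop-1-en-1-amine, CC(C)=C(Cl)N(C)C
Why: Neutral acid chloride formation with an α-chloroenamine; no HCl and no base are present, so the silyl ether and the α-centre are kept.

Step 16
Reactants: 15 enol lactone (4S,6R)-6-{[(1S,3R)-2,2-dimethyl-3-(prop-1-en-2-yl)cyclobutyl]methyl}-6-(3-methylbut-2-en-1-yl)-4-propyl-3,4-dihydro-2H-chromene-2,5,7(6H,8H)-trione; 20 (2S,3S)-3-(tert-butyldimethylsilyloxy)-2-methylbutanoyl chloride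
Product: 22 (4S,6R)-8-[(2S,3S)-3-(tert-butyldimethylsilyloxy)-2-methylbutanoyl]-6-{[(1S,3R)-2,2-dimethyl-3-(prop-1-en-2-yl)cyclobutyl]methyl}-7-hydroxy-6-(3-methylbut-2-en-1-yl)-4-propyl-3,4-dihydro-2H-chromene-2,5(6H)-dione (C5-acylated enol lactone), via trimethylsilyl dienol ether 21 (not isolated)
Conditions: N,O-bis(trimethylsilyl)acetamide, CH2Cl2, rt, evaporate; 20, ZnCl2 (1.5 equiv), 2,6-di-tert-butyl-4-methylpyridine (0.2 equiv), CH2Cl2/Et2O, −20 °C to rt; pH 5 buffer
Reagents that add atoms: none
Why: Lewis-acid-mediated (Mukaiyama-type) C-acylation of a silyl dienol ether; with the enol oxygen capped by silicon the acid chloride–ZnCl2 complex can only attack C5, the one ring carbon still bearing hydrogen, and no nucleophilic acyl-transfer catalyst is present that could move the lactone from O4 to O2 or enolise the α-centre of 20.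

Step 17
Reactants: 22 C5-acylated enol lactone with silyl-protected (2S,3S) side chain
Product: 23 (4S,6R)-6-{[(1S,3R)-2,2-dimethyl-3-(prop-1-en-2-yl)cyclobutyl]methyl}-7-hydroxy-8-[(2S,3S)-3-hydroxy-2-methylbutanoyl]-6-(3-methylbut-2-en-1-yl)-4-propyl-3,4-dihydro-2H-chromene-2,5(6H)-dione
Conditions: HF·pyridine, pyridine, THF, 0 °C to rt
Reagents that add atoms: none
Why: Fluoride cleavage of the silyl ether under buffered, base-free conditions, so that the β-hydroxy ketone neither eliminates nor undergoes retro-aldol cleavage and the lactone and alkenes are untouched.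

Step 18
Reactants: 23 hydroxy ketone (4S,6R)-6-{[(1S,3R)-2,2-dimethyl-3-(prop-1-en-2-yl)cyclobutyl]methyl}-7-hydroxy-8-[(2S,3S)-3-hydroxy-2-methylbutanoyl]-6-(3-methylbut-2-en-1-yl)-4-propyl-3,4-dihydro-2H-chromene-2,5(6H)-dione
Product: 24 ring B-closed enol lactone: δ-lactone of 25 between the carboxyl group and O4, with C2′ (R), C3′ (S), side-chain carbon (S), C1 (R) and (1S,3R) cyclobutane
Conditions: PPh3, diisopropyl azodicarboxylate, THF, 0 °C to rt
Reagents that add atoms: none
Why: Intramolecular Mitsunobu etherification; the acidic enol O6–H, the only free oxygen beside the C5 acyl group because O4 is held in the lactone, displaces the phosphonium-activated (S)-carbinol with inversion to give C2′ (R), while C3′ (S) is untouched, so the two methyl groups come out cis; the same closure is known for o-(3-hydroxy-2-methylbutanoyl)phenols giving 2,3-dimethylchroman-4-ones.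

Step 19
Reactants: 24 ring B-closed enol lactone
Product: 25 (3S)-3-[(2R,3S,8R)-8-{[(1S,3R)-2,2-dimethyl-3-(prop-1-en-2-yl)cyclobutyl]methyl}-5-hydroxy-2,3-dimethyl-8-(3-methylbut-2-en-1-yl)-4,7-dioxo-3,4,7,8-tetrahydro-2H-chromen-6-yl]hexanoic acid (CNP0364345.1)
Conditions: LiOH (3 equiv), THF/H2O, 0 °C, short; 0.5 M HCl to pH 3 at 0 °C
Reagents that add atoms: lithium hydroxide (LiOH), [Li+].[OH-]
Why: Saponification of the enol lactone, an activated ester that should open much faster than the vinylogous ester of ring B; once it is open, the ring A triketonate lowers the acidity of C3′–H, and cold, brief treatment should keep the cis ring B.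

## Compound list

1 | (1R,5R)-α-pinene | CC1=CC[C@@H]2C[C@H]1C2(C)C | starting material
2 | (1R,5R)-verbenone | CC1=CC(=O)[C@@H]2C[C@H]1C2(C)C | intermediate
3 | (1R,3S)-3-acetyl-2,2-dimethylcyclobutane-1-carboxylic acid | CC(=O)[C@H]1C[C@@H](C(=O)O)C1(C)C | intermediate
4 | methyl (1R,3S)-3-acetyl-2,2-dimethylcyclobutane-1-carboxylate | CC(=O)[C@H]1C[C@@H](C(=O)OC)C1(C)C | intermediate
5 | methyl (1R,3R)-2,2-dimethyl-3-(prop-1-en-2-yl)cyclobutane-1-carboxylate | C=C(C)[C@H]1C[C@@H](C(=O)OC)C1(C)C | intermediate
6 | [(1R,3R)-2,2-dimethyl-3-(prop-1-en-2-yl)cyclobutyl]methanol | C=C(C)[C@H]1C[C@@H](CO)C1(C)C | intermediate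
7 | (1R,3R)-1-(iodomethyl)-2,2-dimethyl-3-(prop-1-en-2-yl)cyclobutane | C=C(C)[C@H]1C[C@@H](CI)C1(C)C | intermediate
8 | methyl acetoacetate | COC(=O)CC(C)=O | starting material
9 | methyl 2-{[(1S,3R)-2,2-dimethyl-3-(prop-1-en-2-yl)cyclobutyl]methyl}-3-oxobutanoate (C2 epimers) | C=C(C)[C@H]1C[C@@H](CC(C(C)=O)C(=O)OC)C1(C)C | intermediate
10 | prenyl bromide | CC(C)=CCBr | starting material
11 | methyl 2-acetyl-2-{[(1S,3R)-2,2-dimethyl-3-(prop-1-en-2-yl)cyclobutyl]methyl}-5-methylhex-4-enoate (C2 epimers) | C=C(C)[C@H]1C[C@@H](CC(CC=C(C)C)(C(C)=O)C(=O)OC)C1(C)C | intermediate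
12 | methyl 2-{[(1S,3R)-2,2-dimethyl-3-(prop-1-en-2-yl)cyclobutyl]methyl}-2-(3-methylbut-2-en-1-yl)-3,5-dioxohexanoate (C2 epimers) | C=C(C)[C@H]1C[C@@H](CC(CC=C(C)C)(C(=O)CC(C)=O)C(=O)OC)C1(C)C | intermediate
13 | 2-{[(1S,3R)-2,2-dimethyl-3-(prop-1-en-2-yl)cyclobutyl]methyl}-2-(3-methylbut-2-en-1-yl)cyclohexane-1,3,5-trione | C=C(C)[C@H]1C[C@@H](CC2(CC=C(C)C)C(=O)CC(=O)CC2=O)C1(C)C | intermediate
14 | (E)-hex-2-enal | CCC/C=C/C=O | starting material
15 | (4S,6R)-6-{[(1S,3R)-2,2-dimethyl-3-(prop-1-en-2-yl)cyclobutyl]methyl}-6-(3-methylbut-2-en-1-yl)-4-propyl-3,4-dihydro-2H-chromene-2,5,7(6H,8H)-trione | C=C(C)[C@H]1C[C@@H](C[C@@]2(CC=C(C)C)C(=O)C3=C(OC(=O)C[C@@H]3CCC)CC2=O)C1(C)C | intermediate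
16 | ethyl (S)-3-hydroxybutanoate | CCOC(=O)C[C@H](C)O | starting material
17 | ethyl (2S,3S)-3-hydroxy-2-methylbutanoate | CCOC(=O)[C@@H](C)[C@H](C)O | intermediate
18 | ethyl (2S,3S)-3-(tert-butyldimethylsilyloxy)-2-methylbutanoate | CCOC(=O)[C@@H](C)[C@H](C)O[Si](C)(C)C(C)(C)C | intermediate
19 | (2S,3S)-3-(tert-butyldimethylsilyloxy)-2-methylbutanoic acid | OC(=O)[C@@H](C)[C@H](C)O[Si](C)(C)C(C)(C)C | intermediate
20 | (2S,3S)-3-(tert-butyldimethylsilyloxy)-2-methylbutanoyl chloride | ClC(=O)[C@@H](C)[C@H](C)O[Si](C)(C)C(C)(C)C | intermediate
21 | trimethylsilyl dienol ether of 15 (silicon on O6; the O2 isomer would react at the same carbon) | C=C(C)[C@H]1C[C@@H](C[C@@]2(CC=C(C)C)C(=O)C3=C(OC(=O)C[C@@H]3CCC)C=C2O[Si](C)(C)C)C1(C)C | intermediate (not isolated)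
22 | (4S,6R)-8-[(2S,3S)-3-(tert-butyldimethylsilyloxy)-2-methylbutanoyl]-6-{[(1S,3R)-2,2-dimethyl-3-(prop-1-en-2-yl)cyclobutyl]methyl}-7-hydroxy-6-(3-methylbut-2-en-1-yl)-4-propyl-3,4-dihydro-2H-chromene-2,5(6H)-dione | C=C(C)[C@H]1C[C@@H](C[C@@]2(CC=C(C)C)C(=O)C3=C(OC(=O)C[C@@H]3CCC)C(C(=O)[C@@H](C)[C@H](C)O[Si](C)(C)C(C)(C)C)=C2O)C1(C)C | intermediate
23 | (4S,6R)-6-{[(1S,3R)-2,2-dimethyl-3-(prop-1-en-2-yl)cyclobutyl]methyl}-7-hydroxy-8-[(2S,3S)-3-hydroxy-2-methylbutanoyl]-6-(3-methylbut-2-en-1-yl)-4-propyl-3,4-dihydro-2H-chromene-2,5(6H)-dione | C=C(C)[C@H]1C[C@@H](C[C@@]2(CC=C(C)C)C(=O)C3=C(OC(=O)C[C@@H]3CCC)C(C(=O)[C@@H](C)[C@H](C)O)=C2O)C1(C)C | intermediate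
24 | δ-lactone of 25 between the carboxyl group and O4; C2′ (R), C3′ (S), side-chain carbon (S), C1 (R), cyclobutane (1S,3R) | C=C(C)[C@H]1C[C@@H](C[C@@]2(CC=C(C)C)C(=O)C3=C(OC(=O)C[C@@H]3CCC)C4=C2O[C@H](C)[C@H](C)C4=O)C1(C)C | intermediate
25 | (3S)-3-[(2R,3S,8R)-8-{[(1S,3R)-2,2-dimethyl-3-(prop-1-en-2-yl)cyclobutyl]methyl}-5-hydroxy-2,3-dimethyl-8-(3-methylbut-2-en-1-yl)-4,7-dioxo-3,4,7,8-tetrahydro-2H-chromen-6-yl]hexanoic acid | C=C(C)[C@H]1C[C@@H](C[C@@]2(CC=C(C)C)C(=O)C([C@@H](CCC)CC(=O)O)=C(O)C3=C2O[C@H](C)[C@H](C)C3=O)C1(C)C | target

## Step count and least certain steps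

Total: 19 steps. Longest linear sequence: 15 steps (steps 1–11 and 16–19). Steps 12–15 are a four-step side branch to acid chloride 20.

**Step 11 (key step).** Three processes can fail:
- Poor discrimination between the two ring CH2 groups is the most likely. The arms that differ are two bonds away from the reacting carbon, so the C1 epimer of 15 may form in a similar amount. The antipode of the catalyst would invert both new centres together and cannot correct a wrong pairing.
- Lactonisation onto O2, or migration of the lactone by the carbene, would remove the block on O4.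
- Over-reaction at C5 is possible.

Fallback with known chemistry, from 13 and 14: iminium catalysis with (R)-2-[diphenyl(trimethylsilyloxy)methyl]pyrrolidine and benzoic acid in CH2Cl2 should give, by Michael addition of the trione enol and closure of the aldehyde onto an enol oxygen, the hemiacetal (lactol) F1. Oxidation of the lactol with TEMPO and PhI(OAc)2 returns to the route at 15. The face pairing in this manifold is independent of that of the acyl azolium, which gives a second chance for the choice of ring CH. The hemiacetal equilibrates, so the lactone regiochemistry would then be thermodynamic.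

**Step 16.** The push–pull silyl dienol ether 21 may be too weak a nucleophile, the acyl group may go to oxygen with loss of silicon, or adventitious acid may attack the isopropenylcyclobutane. Fallback from 15 and acid 19: carbodiimide coupling (dicyclohexylcarbodiimide, CH2Cl2, 0 °C) to the O6 enol ester F2, then 1,3-shift of the acyl group from oxygen to C5 with catalytic 4-(dimethylamino)pyridine in toluene. This is the standard route to 2-acylcyclohexane-1,3-diones and comes back at 22. The same catalyst can move the lactone from O4 to O2, so its amount and the reaction time are kept minimal.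

**Step 18.** β-Elimination of the activated carbinol to the enone may outrun substitution. Fallback from 23: deliberate dehydration (EDC, catalytic CuCl, CH2Cl2) to the (E)-2-methylbut-2-enoyl compound F3, which is also what a failed Mitsunobu reaction would leave. A (−)-quinine-catalysed intramolecular oxa-Michael addition follows. This reaction type is known to convert o-tigloylphenols into cis-2,3-dimethylchroman-4-ones by face-selective O-addition and kinetic protonation. It comes back at 24 (quinidine if the sense at C2′ is opposite).

**Step 19.** Hydroxide may epimerise C3′ or open ring B by retro-oxa-Michael reaction before or after the lactone is cleaved. Fallback from 24: opening of the lactone with allyl alcohol and catalytic 4-(dimethylamino)pyridine in CH2Cl2 to the allyl ester F4, then allyl transfer to morpholine with Pd(PPh3)4 (zerovalent palladium) in THF, back at 25. Neither stage uses hydroxide.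

## Further compounds

F1 | step 11 | lactol (2-hydroxy analogue of 15, hemiacetal carbon unspecified) | C=C(C)[C@H]1C[C@@H](C[C@@]2(CC=C(C)C)C(=O)C3=C(OC(O)C[C@@H]3CCC)CC2=O)C1(C)C
F2 | step 16 | O6 enol ester of 15 with acid 19 | C=C(C)[C@H]1C[C@@H](C[C@@]2(CC=C(C)C)C(=O)C3=C(OC(=O)C[C@@H]3CCC)C=C2OC(=O)[C@@H](C)[C@H](C)O[Si](C)(C)C(C)(C)C)C1(C)C
F3 | step 18 | C5-[(E)-2-methylbut-2-enoyl] enol lactone (dehydration product of 23) | C=C(C)[C@H]1C[C@@H](C[C@@]2(CC=C(C)C)C(=O)C3=C(OC(=O)C[C@@H]3CCC)C(C(=O)/C(C)=C/C)=C2O)C1(C)C
F4 | step 19 | allyl ester of 25 | C=C(C)[C@H]1C[C@@H](C[C@@]2(CC=C(C)C)C(=O)C([C@@H](CCC)CC(=O)OCC=C)=C(O)C3=C2O[C@H](C)[C@H](C)C3=O)C1(C)C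
A1 | alternative 1 | (2,2-dimethyl-3-oxocyclobutyl)methyl benzoate | O=C1C[C@@H](COC(=O)c2ccccc2)C1(C)C
A2 | alternative 1 | N-isobutyryl-(2R,5R)-2,5-dimethylpyrrolidine | C[C@@H]1CC[C@@H](C)N1C(=O)C(C)C
A3 | alternative 1 | allyl benzoate | C=CCOC(=O)c1ccccc1
A4 | alternative 2 | enol lactone of the target (same structure as 24) | C=C(C)[C@H]1C[C@@H](C[C@@]2(CC=C(C)C)C(=O)C3=C(OC(=O)C[C@@H]3CCC)C4=C2O[C@H](C)[C@H](C)C4=O)C1(C)C
A5 | alternative 2 | lavandulyl analogue of 24, with a (2S)-5-methyl-2-(prop-1-en-2-yl)hex-4-en-1-yl group on C1 in place of the cyclobutylmethyl group | C=C(C)[C@@H](CC=C(C)C)C[C@@]1(CC=C(C)C)C(=O)C2=C(OC(=O)C[C@@H]2CCC)C2=C1O[C@H](C)[C@H](C)C2=O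
A6 | alternative 3 | 5-propionyl ring A trione (enol form) | C=C(C)[C@H]1C[C@@H](C[C@@]2(CC=C(C)C)C(=O)C=C(O)C(C(=O)CC)=C2O)C1(C)C
A7 | alternative 3 | acid chloride of the enantiopure methyl malonic half-ester carrying the prenyl and cyclobutylmethyl groups | C=C(C)[C@H]1C[C@@H](C[C@@](CC=C(C)C)(C(=O)Cl)C(=O)OC)C1(C)C
A8 | alternative 3 | 2,4-bis(trimethylsilyloxy)hexa-1,3-diene | C=C(O[Si](C)(C)C)C=C(CC)O[Si](C)(C)C
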